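| setting | Saturday's | Friday's | Thursday's | flask |
|---|---|---|---|---|
| starting material | 1 mM | 1 mM | 2 mM | 1.0 mM |
| gas phase | 0.050 mM (held) | 0.050 mM (held) | 0.050 mM (held) | 0.050 mM (held) |
| free catalyst | 0.25 mol% | 0.38 mol% | 0.5 mol% | 0.5 mol% |
| remark | run made earlier | run made earlier | run made earlier |  |
| time |  |  |  | 10 min |

| run | time / min | product / % |
|---|---|---|
| Saturday's | 1.50 | 14 |
| Saturday's | 3.00 | 29 |
| Saturday's | 5.00 | 40 |
| Saturday's | 6.00 | 47 |
| Saturday's | 8.00 | 51 |
| Saturday's | 10.0 | 61 |
| Saturday's | 12.0 | 64 |
| Friday's | 1.50 | 23 |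
| Friday's | 3.00 | 41 |
| Friday's | 5.00 | 56 |
| Friday's | 6.00 | 61 |
| Friday's | 8.00 | 70 |
| Friday's | 10.0 | 76 |
| Friday's | 12.0 | 76 |
| Thursday's | 1.00 | 33 |
| Thursday's | 3.00 | 63 |
| Thursday's | 6.00 | 87 |
| Thursday's | 8.00 | 89 |
| Thursday's | 12.0 | 90 |

(standard deviation of a reading: 1.5 percentage points)

- amount of product at 10 min, in percent of the starting material charged
- the change that raises the amount of product at 10 min, in percent of the starting material charged most ("none" if none brings more than 2 percentage points) (alpha / zeta / delta / none)
- amount of product at 10 min, in percent of the starting material charged, after alpha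

- alpha: doubling the amount of free catalyst, all else as stated
- zeta: doubling the transfer coefficient of the gas phase, all else as stated
- delta: doubling the saturation concentration of gas phase, all else as stated

1. Count turnovers, and read this flask on that clock. Its free catalyst must turn over 200 times to use up the charge of starting material.

2. Take the first reading of each run as pseudo-first-order: Saturday's gives 0.101 min⁻¹, Friday's 0.174 min⁻¹, Thursday's 0.400 min⁻¹. Each goes with the catalyst present, loading times starting material. Pooled and scaled to this flask, they give 4.83 min: the turnover clock, the time in which the starting pace uses up one charge.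

3. Draw the curve. Call one such time a tick. On a plain exponential the curve starts at 0.207 min⁻¹ of the charge, crosses a fraction of 0.5 near 3.35 min, and stands at 63.2% at one tick. Friday's reads 61% at 0.945 ticks.

4. Place 10 min: this flask stands at 2.07 ticks. Friday's last reading, 76%, lies at 1.89 ticks; Thursday's 87% lies at 2.49. Interpolate: my figure is 79.4%.

5. Find the level. Thursday's reads 89% and 90% at 3.31 and 4.97 ticks. Alpha puts this flask at 4.14 ticks, between them, so I expect about 90%. Each run held the gas phase at one level, so zeta and delta stay unread.

6. The forecast gives 80% (75% to 85%), alpha as best and 90% after it, saying “Conversion tracks catalyst × time across all three runs”.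

    gas phase ⇌ dissolved gas, rate k1*(csat - [dissolved gas]) (kL = 0.850 s⁻¹)
    starting material + dissolved gas + free catalyst ⇌ free catalyst + product (K = 2.90 × 10⁵ M⁻¹, k = 2.00 × 10⁷ M⁻² s⁻¹)
    starting material + free catalyst → spent catalyst (k = 2.20 M⁻¹ s⁻¹)

The flask gives 82.8%, and 92.5% after alpha. Delta is best: it adds 13 percentage points, more than the 9.7 points from alpha and the 0.64 points from zeta. At 5.00 min, 1.04 ticks, this flask holds 65.4% product. Now take the neighbour charged with 0.2 mol% free catalyst, time held: it stands at 0.829 ticks, where Saturday's read 51% at 8.00 min, and it gives 50.8%.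

The data are simulated with made-up constants.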